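Ring numbering: C1 (quaternary C–OH bearing C7H2OH), C2 (CHOH), C3 (CHOBz), C4=C5, C6 (CHOBz). O–C1–C7 is a glycolate unit and C6 is allylic through C5=C4, so the carbocycle is the [3,3] product of a six-membered lactone C7(=O)–O–C4 (ring atoms C7, O, C4, C3, C2, C1) that carries C5=C6 as a (Z)-enol benzoate.
Cuts, in retrosynthetic order: C7 alcohol back to the acid; C1–C6 (restoring O–C4) to that lactone; the enol C6–O bond (alkyne plus benzoic acid); C5–C6 (one-carbon homologation of an aldehyde); the lactone C7–O bond.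
Forward: diacetone-D-glucose supplies a D-glucuronate chain (its C6, C5, C4, C3, C2, C1 become C7, C1, C2, C3, C4, C5) in which the oxygen that ends as the C3 benzoate is the only free hydroxyl. The anomeric carbon is homologated to the alkyne, the freed O2 closes the δ-lactone (first ring), benzoic acid is added, and the lactone is contracted to the cyclohexene (the only carbocycle).
Stereochemistry: C2 and C3 are C4 and C3 of D-glucose, untouched. Glucose C2 (ring C4) is destroyed in the rearrangement and relays its configuration, through a boat transition state and the Z-enol ester, to C1 and C6.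

Key step: step 12

Remark: the acyclic and lactone intermediates after the homologation are named as L-gulo-heptonic acid derivatives (acid carbon = C1), which is D-glucuronic acid numbered from its carboxyl end plus one carbon; sugar C2, C3, C4, C5, C6, C7, C1 become ring C1 to C7, and the lactol is used as its anomeric mixture because that centre becomes sp.

Step 1
Reactants: 1 1,2:5,6-di-O-isopropylidene-α-D-glucofuranose
Product: 2 1,2:5,6-di-O-isopropylidene-3-O-(naphthalen-2-ylmethyl)-α-D-glucofuranose
Conditions: NaH, 2-(bromomethyl)naphthalene, Bu4NI (cat.), DMF, 0 °C → rt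
Reagents that add atoms: 2-(bromomethyl)naphthalene, BrCc1ccc2ccccc2c1
Why: Williamson etherification of the only free hydroxyl (O3, the oxygen that will carry the C3 benzoate) gives an ether that survives acid and base and is later removed oxidatively; no stereocentre is touched.

Step 2
Reactants: 2 1,2:5,6-di-O-isopropylidene-3-O-(naphthalen-2-ylmethyl)-α-D-glucofuranose
Product: 3 1,2-O-isopropylidene-3-O-(naphthalen-2-ylmethyl)-α-D-glucofuranose
Conditions: AcOH/H2O (7:3), rt
Reagents that add atoms: none
Why: Acid-catalysed acetal hydrolysis is selective for the terminal 5,6-dioxolane over the ring-fused anomeric 1,2-acetal, a standard differentiation in glucofuranose chemistry.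

Step 3
Reactants: 3 1,2-O-isopropylidene-3-O-(naphthalen-2-ylmethyl)-α-D-glucofuranose
Product: 5 1,2-O-isopropylidene-3-O-(naphthalen-2-ylmethyl)-α-D-glucofuranuronic acid, via aldehyde 4 (not isolated)
Conditions: TEMPO (20 mol %), PhI(OAc)2, MeCN/H2O (1:1), rt
Reagents that add atoms: water, O
Why: Oxoammonium oxidation (TEMPO/PhI(OAc)2) takes the primary alcohol through the aldehyde hydrate to the acid and leaves the secondary 5-hydroxyl alone, as is routine for 3-O-benzyl analogues.

Step 4
Reactants: 5 1,2-O-isopropylidene-3-O-(naphthalen-2-ylmethyl)-α-D-glucofuranuronic acid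
Product: 6 methyl 1,2-O-isopropylidene-3-O-(naphthalen-2-ylmethyl)-α-D-glucofuranuronate
Conditions: MeI, KHCO3, DMF, rt
Reagents that add atoms: iodomethane, CI
Why: SN2 O-alkylation of the carboxylate gives the methyl ester without touching the α-hydroxyl or the stereocentre next to it.

Step 5
Reactants: 6 methyl 1,2-O-isopropylidene-3-O-(naphthalen-2-ylmethyl)-α-D-glucofuranuronate
Product: 7 methyl 5-O-(tert-butyldimethylsilyl)-1,2-O-isopropylidene-3-O-(naphthalen-2-ylmethyl)-α-D-glucofuranuronate
Conditions: TBSOTf, 2,6-lutidine, CH2Cl2, 0 °C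
Reagents that add atoms: tert-butyldimethylsilyl trifluoromethanesulfonate, CC(C)(C)[Si](C)(C)OS(=O)(=O)C(F)(F)F
Why: Silylation of the α-hydroxy ester places the ether that will sit on the quaternary carbon of the target and forces the sugar to remain a furanose once the anomeric acetal is removed.

Step 6
Reactants: 7 methyl 5-O-(tert-butyldimethylsilyl)-1,2-O-isopropylidene-3-O-(naphthalen-2-ylmethyl)-α-D-glucofuranuronate
Product: 8 methyl 5-O-(tert-butyldimethylsilyl)-3-O-(naphthalen-2-ylmethyl)-D-glucofuranuronate (α/β lactol)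
Conditions: CF3CO2H/H2O (9:1), 0 °C
Reagents that add atoms: none
Why: Hydrolysis of the anomeric acetal frees the lactol, while the silyl ether, deactivated towards acid by the neighbouring ester, and the naphthylmethyl ether are expected to survive the short exposure.

Step 7
Reactants: 8 methyl 5-O-(tert-butyldimethylsilyl)-3-O-(naphthalen-2-ylmethyl)-D-glucofuranuronate; 9 dimethyl (1-diazo-2-oxopropyl)phosphonate
Product: 11 2-O-(tert-butyldimethylsilyl)-6,7-dideoxy-4-O-(naphthalen-2-ylmethyl)-L-gulo-hept-6-ynono-1,5-lactone (3-OH free), via alkynyl hydroxy ester 10 (not isolated)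
Conditions: K2CO3, MeOH, 0 °C → rt; then 10-camphorsulfonic acid (cat.), PhMe, 40 °C
Reagents that add atoms: none
Why: The Ohira–Bestmann form of the Seyferth–Gilbert homologation converts the open-chain aldehyde of the lactol into the terminal alkyne, and acid then closes the only unstrained lactone on offer, from the propargylic O5, since O4 is etherified and O3 could only give a β-lactone; the four stereocentres are carried over unchanged.

Step 8
Reactants: 11 2-O-(tert-butyldimethylsilyl)-6,7-dideoxy-4-O-(naphthalen-2-ylmethyl)-L-gulo-hept-6-ynono-1,5-lactone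
Product: 12 2,3-di-O-(tert-butyldimethylsilyl)-6,7-dideoxy-4-O-(naphthalen-2-ylmethyl)-L-gulo-hept-6-ynono-1,5-lactone
Conditions: TBSOTf, 2,6-lutidine, CH2Cl2, 0 °C → rt
Reagents that add atoms: tert-butyldimethylsilyl trifluoromethanesulfonate, CC(C)(C)[Si](C)(C)OS(=O)(=O)C(F)(F)F
Why: Silylation of the remaining hydroxyl under a non-nucleophilic base gives the bis-silyl ether, on which any material whose silyl group had moved from O2 to O3 in the carbonate step converges.

Step 9
Reactants: 12 2,3-di-O-(tert-butyldimethylsilyl)-6,7-dideoxy-4-O-(naphthalen-2-ylmethyl)-L-gulo-hept-6-ynono-1,5-lactone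
Product: 13 2,3-di-O-(tert-butyldimethylsilyl)-6,7-dideoxy-L-gulo-hept-6-ynono-1,5-lactone (4-OH free)
Conditions: DDQ, CH2Cl2/pH 7 buffer (10:1), rt
Reagents that add atoms: none
Why: Oxidative cleavage of the 2-naphthylmethyl ether by DDQ spares silyl ethers, lactone and alkyne, and the 4-hydroxy-δ-lactone is acylated directly afterwards so that it has no time to translactonise to the γ-lactone.

Step 10
Reactants: 13 2,3-di-O-(tert-butyldimethylsilyl)-6,7-dideoxy-L-gulo-hept-6-ynono-1,5-lactone
Product: 14 4-O-benzoyl-2,3-di-O-(tert-butyldimethylsilyl)-6,7-dideoxy-L-gulo-hept-6-ynono-1,5-lactone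
Conditions: BzCl, pyridine, DMAP (cat.), CH2Cl2, 0 °C → rt
Reagents that add atoms: benzoyl chloride, O=C(Cl)c1ccccc1
Why: DMAP-catalysed acylation of the secondary alcohol installs the benzoate that ends at C3 of the target and closes off the γ-lactone pathway.

Step 11
Reactants: 14 4-O-benzoyl-2,3-di-O-(tert-butyldimethylsilyl)-6,7-dideoxy-L-gulo-hept-6-ynono-1,5-lactone; 15 benzoic acid
Product: 16 (6Z)-4,7-di-O-benzoyl-2,3-di-O-(tert-butyldimethylsilyl)-6-deoxy-L-gulo-hept-6-enono-1,5-lactone (δ-lactone with a (Z)-2-(benzoyloxy)vinyl group on C5)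
Conditions: Ru(η3-CH2C(CH3)CH2)2[Ph2P(CH2)4PPh2] (5 mol %), PhMe, 65 °C
Reagents that add atoms: none
Why: Ruthenium-catalysed anti-Markovnikov hydro-acyloxylation of a terminal alkyne, in which benzoate adds to the carbene carbon of a ruthenium vinylidene, delivers the (Z)-enol ester under neutral conditions tolerated by lactone, benzoate and silyl ethers.

Step 12
Reactants: 16 (6Z)-4,7-di-O-benzoyl-2,3-di-O-(tert-butyldimethylsilyl)-6-deoxy-L-gulo-hept-6-enono-1,5-lactone
Product: 19 3,6-bis(benzoyloxy)-1,2-bis(tert-butyldimethylsilyloxy)cyclohex-4-ene-1-carboxylic acid configured as in the target (O1 cis to the C6 benzoate and trans to O2; O2 trans to the C3 benzoate), via silyl ketene acetal 17 (not isolated), via trimethylsilyl ester 18 (not isolated)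
Conditions: Me3SiCl/Et3N (premixed), LiN(SiMe3)2, THF, −78 °C → rt; PhMe, 90 °C; then aq. citric acid
Reagents that add atoms: chlorotrimethylsilane, C[Si](C)(C)Cl (its silyl group is carried by 17 and 18 and is lost on work-up)
Why: Proposed new method: the hindered amide removes the only acidic C–H (sugar C2) and the enolate is silylated in situ to the cyclic ketene acetal 17, whose C2=C1(OSi)–O5 unit and (Z)-enol benzoate C6=C7 (sugar numbering) are held by the lactone ring in a boat-shaped six-atom array, so a concerted suprafacial [3,3] shift makes the ring C1–C6 bond, breaks O–C4 and leaves C4=C5 as the ring cis-alkene; the closest known reactions are the Ireland–Claisen ring contraction of 6-alkenyl lactones to cycloalkene carboxylic acids and glycolate Ireland–Claisen rearrangements onto heteroatom-substituted alkenes such as vinylsilanes, and the enol ester, which has no acidic hydrogen and is at least as electron-rich as those alkenes, is expected to follow the same path. The cyclohexene closes by this pericyclic C–C bond formation inside a bicyclo[2.2.2]octane-like transition state with ring C1 and C4 as bridgeheads and C2–C3, C7–O and C6=C5 as the three bridges, a chair being out of reach for a six-membered lactone. Ring C1 is controlled by the stereocentre that is lost (sugar C5): the C7–O bridge stays on the face from which the alkenyl group is delivered, so C7 ends cis to O2 and trans to the C3 benzoate and the C1 oxygen is turned to the other face. Ring C6 is controlled by the Z geometry of the enol ester, because in the boat the substituent cis to ring C4 points towards the C2–C3 bridge, which puts the C6 benzoate cis to the C1 oxygen. The step needs O-silylation to outrun β-elimination of the neighbouring silyloxy group and acyl transfer from the enol ester, which Me3SiCl/Et3N already present at −78 °C when the base is added is meant to secure.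

Step 13
Reactants: 19 3,6-bis(benzoyloxy)-1,2-bis(tert-butyldimethylsilyloxy)cyclohex-4-ene-1-carboxylic acid
Product: 20 3,6-bis(benzoyloxy)-1,2-bis(tert-butyldimethylsilyloxy)-1-(hydroxymethyl)cyclohex-4-ene, configured as in the target
Conditions: BH3·THF, THF, 0 °C → rt; then MeOH
Reagents that add atoms: none
Why: Borane reduces a carboxylic acid through its acyloxyborane far faster than it attacks benzoates and faster than it hydroborates the hindered alkene between two allylic esters, so only C7 should be taken to the alcohol level.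

Step 14
Reactants: 20 3,6-bis(benzoyloxy)-1,2-bis(tert-butyldimethylsilyloxy)-1-(hydroxymethyl)cyclohex-4-ene
Product: 21 (1R,2S,3R,6S)-1,2-dihydroxy-1-(hydroxymethyl)cyclohex-4-ene-3,6-diyl dibenzoate (ring numbering of the plan)
Conditions: HF·pyridine, pyridine, THF, 0 °C → rt
Reagents that add atoms: none
Why: Acidic fluoride cleaves the secondary and the tertiary silyl ether without the benzoyl migration that basic fluoride would invite, which reveals the triol.

Compound list
1 | 1,2:5,6-di-O-isopropylidene-α-D-glucofuranose | CC1(C)OC[C@@H](O1)[C@H]2O[C@@H]3OC(C)(C)O[C@@H]3[C@H]2O | starting material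
2 | 1,2:5,6-di-O-isopropylidene-3-O-(naphthalen-2-ylmethyl)-α-D-glucofuranose | CC1(C)OC[C@@H](O1)[C@H]2O[C@@H]3OC(C)(C)O[C@@H]3[C@H]2OCc4ccc5ccccc5c4 | intermediate
3 | 1,2-O-isopropylidene-3-O-(naphthalen-2-ylmethyl)-α-D-glucofuranose | OC[C@@H](O)[C@H]1O[C@@H]2OC(C)(C)O[C@@H]2[C@H]1OCc3ccc4ccccc4c3 | intermediate
4 | 1,2-O-isopropylidene-3-O-(naphthalen-2-ylmethyl)-α-D-gluco-hexodialdo-1,4-furanose | O=C[C@@H](O)[C@H]1O[C@@H]2OC(C)(C)O[C@@H]2[C@H]1OCc3ccc4ccccc4c3 | intermediate
5 | 1,2-O-isopropylidene-3-O-(naphthalen-2-ylmethyl)-α-D-glucofuranuronic acid | OC(=O)[C@@H](O)[C@H]1O[C@@H]2OC(C)(C)O[C@@H]2[C@H]1OCc3ccc4ccccc4c3 | intermediate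
6 | methyl 1,2-O-isopropylidene-3-O-(naphthalen-2-ylmethyl)-α-D-glucofuranuronate | COC(=O)[C@@H](O)[C@H]1O[C@@H]2OC(C)(C)O[C@@H]2[C@H]1OCc3ccc4ccccc4c3 | intermediate
7 | methyl 5-O-(tert-butyldimethylsilyl)-1,2-O-isopropylidene-3-O-(naphthalen-2-ylmethyl)-α-D-glucofuranuronate | COC(=O)[C@@H](O[Si](C)(C)C(C)(C)C)[C@H]1O[C@@H]2OC(C)(C)O[C@@H]2[C@H]1OCc3ccc4ccccc4c3 | intermediate
8 | methyl 5-O-(tert-butyldimethylsilyl)-3-O-(naphthalen-2-ylmethyl)-D-glucofuranuronate (anomeric mixture) | COC(=O)[C@@H](O[Si](C)(C)C(C)(C)C)[C@H]1OC(O)[C@H](O)[C@H]1OCc2ccc3ccccc3c2 | intermediate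
9 | dimethyl (1-diazo-2-oxopropyl)phosphonate | COP(=O)(OC)C(=[N+]=[N-])C(C)=O | starting material
10 | methyl 2-O-(tert-butyldimethylsilyl)-6,7-dideoxy-4-O-(naphthalen-2-ylmethyl)-L-gulo-hept-6-ynonate | COC(=O)[C@@H](O[Si](C)(C)C(C)(C)C)[C@@H](O)[C@H](OCc1ccc2ccccc2c1)[C@@H](O)C#C | intermediate
11 | 2-O-(tert-butyldimethylsilyl)-6,7-dideoxy-4-O-(naphthalen-2-ylmethyl)-L-gulo-hept-6-ynono-1,5-lactone | O=C1O[C@@H](C#C)[C@@H](OCc2ccc3ccccc3c2)[C@H](O)[C@@H]1O[Si](C)(C)C(C)(C)C | intermediate
12 | 2,3-di-O-(tert-butyldimethylsilyl)-6,7-dideoxy-4-O-(naphthalen-2-ylmethyl)-L-gulo-hept-6-ynono-1,5-lactone | O=C1O[C@@H](C#C)[C@@H](OCc2ccc3ccccc3c2)[C@H](O[Si](C)(C)C(C)(C)C)[C@@H]1O[Si](C)(C)C(C)(C)C | intermediate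
13 | 2,3-di-O-(tert-butyldimethylsilyl)-6,7-dideoxy-L-gulo-hept-6-ynono-1,5-lactone | O=C1O[C@@H](C#C)[C@@H](O)[C@H](O[Si](C)(C)C(C)(C)C)[C@@H]1O[Si](C)(C)C(C)(C)C | intermediate
14 | 4-O-benzoyl-2,3-di-O-(tert-butyldimethylsilyl)-6,7-dideoxy-L-gulo-hept-6-ynono-1,5-lactone | O=C1O[C@@H](C#C)[C@@H](OC(=O)c2ccccc2)[C@H](O[Si](C)(C)C(C)(C)C)[C@@H]1O[Si](C)(C)C(C)(C)C | intermediate
15 | benzoic acid | O=C(O)c1ccccc1 | starting material
16 | (6Z)-4,7-di-O-benzoyl-2,3-di-O-(tert-butyldimethylsilyl)-6-deoxy-L-gulo-hept-6-enono-1,5-lactone | O=C1O[C@@H](/C=C\OC(=O)c2ccccc2)[C@@H](OC(=O)c2ccccc2)[C@H](O[Si](C)(C)C(C)(C)C)[C@@H]1O[Si](C)(C)C(C)(C)C | intermediate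
17 | cyclic trimethylsilyl ketene acetal of 16 (sugar C1=C2 enol ether) | C[Si](C)(C)OC1=C(O[Si](C)(C)C(C)(C)C)[C@@H](O[Si](C)(C)C(C)(C)C)[C@H](OC(=O)c2ccccc2)[C@H](/C=C\OC(=O)c2ccccc2)O1 | intermediate
18 | trimethylsilyl ester of 19 | O=C(O[C@H]1C=C[C@@H](OC(=O)c2ccccc2)[C@H](O[Si](C)(C)C(C)(C)C)[C@]1(O[Si](C)(C)C(C)(C)C)C(=O)O[Si](C)(C)C)c1ccccc1 | intermediate
19 | 3,6-bis(benzoyloxy)-1,2-bis(tert-butyldimethylsilyloxy)cyclohex-4-ene-1-carboxylic acid, configured as in 21 | O=C(O[C@H]1C=C[C@@H](OC(=O)c2ccccc2)[C@H](O[Si](C)(C)C(C)(C)C)[C@]1(O[Si](C)(C)C(C)(C)C)C(=O)O)c1ccccc1 | intermediate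
20 | 3,6-bis(benzoyloxy)-1,2-bis(tert-butyldimethylsilyloxy)-1-(hydroxymethyl)cyclohex-4-ene, configured as in 21 | O=C(O[C@H]1C=C[C@@H](OC(=O)c2ccccc2)[C@H](O[Si](C)(C)C(C)(C)C)[C@]1(O[Si](C)(C)C(C)(C)C)CO)c1ccccc1 | intermediate
21 | (1R,2S,3R,6S)-1,2-dihydroxy-1-(hydroxymethyl)cyclohex-4-ene-3,6-diyl dibenzoate | O=C(O[C@H]1C=C[C@@H](OC(=O)c2ccccc2)[C@H](O)[C@]1(O)CO)c1ccccc1 | target

Total step count: 14. Longest linear sequence: 14 steps (1 to 21).

Steps most likely to fail

Step 12. The lithium enolate may lose the neighbouring silyloxy group by β-elimination before it is silylated. The enol benzoate may transfer its acyl group to the enolate or the amide base. The rearrangement barrier may also be so high with this alkene that the ketene acetal decomposes on heating. The fallback uses known chemistry and sets out from alkynyl lactone 14. Ruthenium-catalysed trans-hydrosilylation ([RuCl2(η6-p-cymene)]2, HSi(OEt)3) should give the (Z)-alkenylsilane lactone F1. The same base and silyl chloride then bring about a lactone contraction onto a vinylsilane, both elements being precedented. It runs through the silyl ketene acetal F2 and the trimethylsilyl ester F3 to the allylsilane acid F4, which carries silicon where the C6 oxygen belongs. Tamao–Kumada oxidation (H2O2, KF, KHCO3) replaces silicon by hydroxyl with retention to give the hydroxy acid F5. Benzoylation (BzCl, pyridine, aqueous work-up) rejoins the route at 19.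

Step 7. The furanose lactol may open slowly in methanolic carbonate. Migration of the silyl group towards the propargylic oxygen, epimerisation next to the masked aldehyde, or β-elimination of the naphthylmethoxy group could then compete with homologation. The fallback is a Colvin homologation under aprotic, cryogenic conditions and sets out from lactol 8. Lithium trimethylsilyldiazomethanide (Me3SiCHN2, LiN(i-Pr)2, THF, −78 → 0 °C) adds to the open-chain aldehyde. Peterson-type elimination and 1,2-hydrogen shift of the alkylidene carbene give the same hydroxy ester 10 without methoxide being present. The acid lactonisation of the main route rejoins at 11, and no new compound is involved.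

Step 11. The propargylic lactone C–O bond may ionise at the ruthenium vinylidene stage, or regio- and Z-selectivity may erode next to the crowded ring. The fallback sets out from 14. Rhodium-catalysed trans-hydroboration ([RhCl(C8H12)]2, P(i-Pr)3, Et3N, pinacolborane) should give the (Z)-alkenylboronate lactone F6. Oxidative coupling with benzoic acid 15 mediated by Cu(OAc)2 (Et3N, molecular sieves, air) then forms the enol C–O bond with retention of alkene geometry and rejoins at 16.

Further compounds
F1 | step 12 | (6Z)-4-O-benzoyl-2,3-di-O-(tert-butyldimethylsilyl)-6,7-dideoxy-7-(triethoxysilyl)-L-gulo-hept-6-enono-1,5-lactone | O=C1O[C@@H](/C=C\[Si](OCC)(OCC)OCC)[C@@H](OC(=O)c2ccccc2)[C@H](O[Si](C)(C)C(C)(C)C)[C@@H]1O[Si](C)(C)C(C)(C)C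
F2 | step 12 | cyclic trimethylsilyl ketene acetal of F1 | C[Si](C)(C)OC1=C(O[Si](C)(C)C(C)(C)C)[C@@H](O[Si](C)(C)C(C)(C)C)[C@H](OC(=O)c2ccccc2)[C@H](/C=C\[Si](OCC)(OCC)OCC)O1
F3 | step 12 | trimethylsilyl ester of F4 | CCO[Si](OCC)(OCC)[C@H]1C=C[C@@H](OC(=O)c2ccccc2)[C@H](O[Si](C)(C)C(C)(C)C)[C@]1(O[Si](C)(C)C(C)(C)C)C(=O)O[Si](C)(C)C
F4 | step 12 | 3-(benzoyloxy)-1,2-bis(tert-butyldimethylsilyloxy)-6-(triethoxysilyl)cyclohex-4-ene-1-carboxylic acid, silicon cis to O1, other centres as in 19 | CCO[Si](OCC)(OCC)[C@H]1C=C[C@@H](OC(=O)c2ccccc2)[C@H](O[Si](C)(C)C(C)(C)C)[C@]1(O[Si](C)(C)C(C)(C)C)C(=O)O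
F5 | step 12 | 3-(benzoyloxy)-1,2-bis(tert-butyldimethylsilyloxy)-6-hydroxycyclohex-4-ene-1-carboxylic acid, configured as in 19 | O[C@H]1C=C[C@@H](OC(=O)c2ccccc2)[C@H](O[Si](C)(C)C(C)(C)C)[C@]1(O[Si](C)(C)C(C)(C)C)C(=O)O
F0 | step 7 | none | none
F6 | step 11 | (6Z)-4-O-benzoyl-2,3-di-O-(tert-butyldimethylsilyl)-6,7-dideoxy-7-(4,4,5,5-tetramethyl-1,3,2-dioxaborolan-2-yl)-L-gulo-hept-6-enono-1,5-lactone | O=C1O[C@@H](/C=C\B2OC(C)(C)C(C)(C)O2)[C@@H](OC(=O)c3ccccc3)[C@H](O[Si](C)(C)C(C)(C)C)[C@@H]1O[Si](C)(C)C(C)(C)C
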